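**Retrosynthetic overview**
1. The last operations install the 1,1-disubstituted alkene (methylenation of a side-chain ketone) and the angular methyl next to the ring ketone (reductive methylation of an α-acetoxy ketone).
2. Key disconnection: ring C is the cyclohexanone made of C=O, its α-quaternary carbon, the quaternary bridgehead, the bridge CH2, the side-chain CH and the CH bridgehead. It is cut at CH2–CH and at C(=O)–C(α) in one operation.
3. Enabling feature, first half: in ring C the α-carbon, the quaternary bridgehead and the CH2 are 1,3-related. They are the three carbons of a cyclopropanol fused to ring B, with a nucleophilic CH2 and a latent ketone. Second half: the side-chain CH, the CH bridgehead and C=O are the β, α and formyl carbons of a (Z)-4-oxo-2-enal, with an electrophilic β-carbon and a formyl group that a carbene can umpole.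
4. The enal is unmasked from a 2,4-disubstituted furan with singlet oxygen, and the cyclopropanol comes from a silyl dienol ether (Simmons–Smith). The two halves are joined by a Negishi coupling of a (Z)-vinyl iodide with a 2-iodoenone.
5. Ring order: B (Birch reduction of an arene), D (oxa-Michael lactone), cyclopropane, then ring A (cyclohexene) and ring C together in the key step.

Key step: step 12

Assumption: compounds 1, 5 and 6 are taken as commercial. The ring stereocentre of 3, 4, 14 and 15 should form as a mixture of epimers and is drawn in the configuration that the equilibration in step 8 selects.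

**Step 1**
Reactants: 1 (S)-2-(4-methoxyphenyl)propanoic acid
Product: 2 (S)-2-(4-methoxycyclohexa-1,4-dien-1-yl)propanoic acid
Conditions: Li, NH3(l), t-BuOH, THF, −78 °C
Reagents that add atoms: none
Why: Birch reduction of the anisole as its lithium carboxylate should give the 1-methoxy-1,4-diene, with regiochemistry fixed by the two donor substituents, while the carboxylate protects the side-chain stereocentre from α-deprotonation.

**Step 2**
Reactants: 2 (S)-2-(4-methoxycyclohexa-1,4-dien-1-yl)propanoic acid
Product: 3 methyl (2S)-2-[(1R)-4-oxocyclohex-2-en-1-yl]propanoate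
Conditions: HCl (1 M in MeOH), rt; then H2O, 40 °C
Reagents that add atoms: methanol (CO); water (O)
Why: Fischer esterification and enol ether hydrolysis, followed by acid-catalysed migration of the alkene into conjugation, should give the 4-substituted enone, whose new ring stereocentre is not controlled here and is corrected in step 8.

**Step 3**
Reactants: 3 methyl (2S)-2-[(1R)-4-oxocyclohex-2-en-1-yl]propanoate
Product: 4 methyl (2S)-2-[(1S)-3-iodo-4-oxocyclohex-2-en-1-yl]propanoate
Conditions: I2, pyridine, CH2Cl2, rt
Reagents that add atoms: iodine (II)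
Why: Johnson α-iodination (pyridine conjugate addition, iodination of the enolate, elimination) places iodine only on the α-carbon of the enone and creates no stereocentre.

**Step 4**
Reactants: 5 furan-3-carbaldehyde; 6 5-bromo-2-methylpent-2-ene
Product: 10 5-(4-methylpent-3-en-1-yl)furan-3-carbaldehyde, via amino alkoxide 7 (not isolated), via lithiated amino alkoxide 8 (not isolated), via alkylated amino alkoxide 9 (not isolated)
Conditions: morpholine, n-BuLi, THF, −78 °C; 5; s-BuLi, −78 °C; 6, −78 °C to rt; then H2O
Reagents that add atoms: none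
Why: In situ protection of the aldehyde as an α-amino alkoxide shields C2, so directed lithiation should occur at C5, and alkylation followed by aqueous release gives the 2,4-disubstituted furan pattern.

**Step 5**
Reactants: 10 5-(4-methylpent-3-en-1-yl)furan-3-carbaldehyde
Product: 11 4-[(Z)-2-iodoprop-1-en-1-yl]-2-(4-methylpent-3-en-1-yl)furan
Conditions: EtPPh3I, n-BuLi, THF, 0 °C; I2, −78 °C; NaHMDS, −20 °C; 10, −78 °C
Reagents that add atoms: ethyltriphenylphosphonium iodide (CC[P+](c1ccccc1)(c1ccccc1)c1ccccc1.[I-]); iodine (II)
Why: Stork–Zhao-type Wittig olefination with the α-iodoethylidene ylide should give, under kinetic control, the (Z)-trisubstituted vinyl iodide with iodine cis to the furan, which is the geometry the later ring closure requires.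

**Step 6**
Reactants: 11 4-[(Z)-2-iodoprop-1-en-1-yl]-2-(4-methylpent-3-en-1-yl)furan; 4 methyl (2S)-2-[(1S)-3-iodo-4-oxocyclohex-2-en-1-yl]propanoate
Product: 14 methyl (2S)-2-[(1R)-3-{(Z)-1-[5-(4-methylpent-3-en-1-yl)furan-3-yl]prop-1-en-2-yl}-4-oxocyclohex-2-en-1-yl]propanoate, via alkenyllithium 12 (not isolated), via alkenylzinc bromide 13 (not isolated)
Conditions: 11, t-BuLi (2 equiv), Et2O, −78 °C; ZnBr2, THF, −78 to 0 °C; 4, Pd(PPh3)4 (5 mol%), THF, rt
Reagents that add atoms: none
Why: Iodine–lithium exchange, transmetalation to zinc and Negishi coupling all proceed with retention of alkene geometry, and the organozinc tolerates both the ester and the enone.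

**Step 7**
Reactants: 14 the coupled enone methyl ester
Product: 15 (2S)-2-[(1R)-3-{(Z)-1-[5-(4-methylpent-3-en-1-yl)furan-3-yl]prop-1-en-2-yl}-4-oxocyclohex-2-en-1-yl]propanoic acid
Conditions: LiOH, THF/H2O, 0 °C; then 1 M HCl
Reagents that add atoms: lithium hydroxide ([Li+].[OH-])
Why: Plain saponification of the methyl ester, in which any epimerisation at the γ-carbon of the enone is harmless because the next step equilibrates that centre.

**Step 8**
Reactants: 15 the dienone acid
Product: 17 cis-fused 6-(tert-butyldimethylsilyloxy)-3-methyl-7-{(Z)-1-[5-(4-methylpent-3-en-1-yl)furan-3-yl]prop-1-en-2-yl}-3a,4,5,7a-tetrahydro-1-benzofuran-2(3H)-one (3-methyl on the convex face), via keto lactone 16 (not isolated)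
Conditions: DBU (20 mol%), CH2Cl2, rt; then Et3N, TBSOTf, −78 to 0 °C
Reagents that add atoms: tert-butyldimethylsilyl triflate (CC(C)(C)[Si](C)(C)OS(=O)(=O)C(F)(F)F)
Why: Reversible intramolecular oxa-Michael addition can only close the five-membered lactone cis, and DBU equilibrates the γ-stereocentre so that the fixed (S)-methyl carbon selects the lactone with its methyl on the convex face, which soft enolisation toward the doubly activated α-carbon then traps as the conjugated silyl dienol ether.

**Step 9**
Reactants: 17 the lactone silyl dienol ether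
Product: 18 siloxycyclopropane (CH2 added across the O-silylated C6=C7 alkene of 17 on the face opposite to the lactone ring)
Conditions: Et2Zn, CH2I2, CH2Cl2/DME, −20 to 0 °C
Reagents that add atoms: diiodomethane (ICI)
Why: In the Simmons–Smith reaction (Furukawa variant) the electrophilic zinc carbenoid should choose the most electron-rich alkene, the silyl enol ether, and approach the convex face of the cis-fused bicycle, which sets the quaternary carbon with its CH2 anti to the lactone oxygen.

**Step 10**
Reactants: 18 the siloxycyclopropane
Product: 20 (Z)-4-oxo-2-enal silyl ether (furan opened to OHC–C(alkenyl)=CH–C(=O)–CH2CH2CH=CMe2, the two carbonyl groups cis), via furan endoperoxide 19 (not isolated)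
Conditions: O2, tetraphenylporphyrin (cat.), hν, CH2Cl2, −78 °C; then Me2S, −78 °C to rt
Reagents that add atoms: oxygen (O=O)
Why: The [4+2] addition of singlet oxygen to a furan is much faster than the ene reaction of a trisubstituted alkene, and sulfide reduction of the endoperoxide delivers the enedicarbonyl with the cis geometry inherited from the ring.

**Step 11**
Reactants: 20 the (Z)-4-oxo-2-enal silyl ether
Product: 21 free cyclopropanol (same skeleton as 20 with OH in place of OSi)
Conditions: TBAF, AcOH, THF, 0 °C
Reagents that add atoms: none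
Why: Buffered fluoride desilylation frees the tertiary cyclopropanol without generating a free alkoxide, and 21 is used at once.

**Step 12**
Reactants: 21 the cyclopropanol (Z)-4-oxo-2-enal
Product: 23 bicyclo[2.2.2]octenone α-ketol (the target skeleton with OH in place of the angular methyl and C=O in place of C=CH2), via spiro keto aldehyde 22 (not isolated)
Conditions: Et2Zn (20 mol%), 2-(dimethylamino)ethanol (25 mol%), 2-(pentafluorophenyl)-6,7-dihydro-5H-pyrrolo[2,1-c][1,2,4]triazol-2-ium tetrafluoroborate (20 mol%), i-Pr2NEt (30 mol%), THF, 40 °C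
Reagents that add atoms: none
Why: Proposed new method: the zinc alkoxide of 21 should release the ring strain by breaking the carbinol–CH2 bond, and the resulting primary zinc homoenolate adds 6-endo-trig to the β-CH of the enal, closing ring A and unveiling the ring-B ketone of 22; the closest known reaction types are the zinc-catalysed conjugate addition of cyclopropanol-derived homoenolates to enones and the one-pot Michael/cross-benzoin cascades. The triazolylidene then adds to the freed aldehyde, and its Breslow intermediate attacks the new ketone 6-exo-trig across the boat of ring A, which closes ring C and with it the bicyclo[2.2.2]octene, as in crossed aldehyde–ketone benzoin closures onto ketones flanked by a quaternary carbon. The side-chain CH is set in the first closure: the cis-enedicarbonyl geometry puts the acyl group in the outside, pseudo-equatorial position, and 1,2-allylic strain with the vinylic methyl pushes the bulkier O-bearing ring-B carbon axial, so the acyl group ends up cis to the ketone carbon. The CH bridgehead is α to the aldehyde and epimerisable, so only the epimer with an axial formyl group is drained into product, and the carbinol carbon can be reached only from the face lying between the two existing bridges. Three selectivities are required: zinc must end on the primary CH2 rather than on the quaternary dienyl-substituted carbon, attack must occur at the unsubstituted β-CH (six-membered ring) rather than at the fully substituted alkene carbon (five-membered ring), and the pairing of the four termini must be correct. The pairing is secured because the ketone does not exist before the first bond is made, so the formyl carbon has no partner until the CH2–CH bond has formed.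

**Step 13**
Reactants: 23 the α-ketol
Product: 24 α-acetoxy ketone (tertiary acetate of 23)
Conditions: Ac2O, DMAP, Et3N, CH2Cl2, 40 °C
Reagents that add atoms: acetic anhydride (CC(=O)OC(C)=O)
Why: DMAP-catalysed acylation converts the only hydroxyl group into a reductively cleavable leaving group and blocks α-ketol rearrangement, without touching any stereocentre.

**Step 14**
Reactants: 24 the α-acetoxy ketone
Product: 25 methylenated α-acetoxy ketone (side-chain C=O converted to C=CH2)
Conditions: Cp2TiMe2, toluene, 65 °C
Reagents that add atoms: dimethyltitanocene ([CH3-].[CH3-].[Ti+4].c1cc[cH-]c1.c1cc[cH-]c1)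
Why: The non-basic Petasis methylenation should take the accessible side-chain ketone in preference to the ring ketone (flanked by a fully substituted carbon and a bridgehead) and to the two esters, and it leaves the adjacent epimerisable CH untouched.

**Step 15**
Reactants: 25 the methylenated α-acetoxy ketone
Product: 27 target CNP0385704.2, via copper enolate 26 (not isolated)
Conditions: CuI, MeLi, Et2O, 0 °C; 25, −78 to −20 °C; then MeI, THF/DMPU, −20 °C to rt
Reagents that add atoms: iodomethane (CI)
Why: Reductive cleavage of the α-acetoxy ketone by lithium dimethylcuprate gives the only possible enolate (the other α-carbon is a bridgehead), and enolate alkylation with iodomethane should occur from the face next to the C(Me)=CH bridge, because the other face is covered by the CH2–CH bridge and its side chain.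

**Compound list**
1 | (S)-2-(4-methoxyphenyl)propanoic acid | COc1ccc(cc1)[C@H](C)C(=O)O | starting material
2 | (S)-2-(4-methoxycyclohexa-1,4-dien-1-yl)propanoic acid | COC1=CCC(=CC1)[C@H](C)C(=O)O | intermediate
3 | methyl (2S)-2-[(1R)-4-oxocyclohex-2-en-1-yl]propanoate | COC(=O)[C@@H](C)[C@H]1C=CC(=O)CC1 | intermediate
4 | methyl (2S)-2-[(1S)-3-iodo-4-oxocyclohex-2-en-1-yl]propanoate | COC(=O)[C@@H](C)[C@H]1C=C(I)C(=O)CC1 | intermediate
5 | furan-3-carbaldehyde | O=Cc1ccoc1 | starting material
6 | 5-bromo-2-methylpent-2-ene | CC(C)=CCCBr | starting material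
7 | lithium (furan-3-yl)(morpholin-4-yl)methoxide | [Li]OC(N1CCOCC1)c1ccoc1 | intermediate
8 | lithium (5-lithiofuran-3-yl)(morpholin-4-yl)methoxide | [Li]OC(N1CCOCC1)c1coc([Li])c1 | intermediate
9 | lithium [5-(4-methylpent-3-en-1-yl)furan-3-yl](morpholin-4-yl)methoxide | [Li]OC(N1CCOCC1)c1coc(CCC=C(C)C)c1 | intermediate
10 | 5-(4-methylpent-3-en-1-yl)furan-3-carbaldehyde | O=Cc1coc(CCC=C(C)C)c1 | intermediate
11 | 4-[(Z)-2-iodoprop-1-en-1-yl]-2-(4-methylpent-3-en-1-yl)furan | C/C(I)=C/c1coc(CCC=C(C)C)c1 | intermediate
12 | (Z)-alkenyllithium from 11 | C/C([Li])=C/c1coc(CCC=C(C)C)c1 | intermediate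
13 | (Z)-alkenylzinc bromide from 12 | C/C([Zn]Br)=C/c1coc(CCC=C(C)C)c1 | intermediate
14 | methyl (2S)-2-[(1R)-3-{(Z)-1-[5-(4-methylpent-3-en-1-yl)furan-3-yl]prop-1-en-2-yl}-4-oxocyclohex-2-en-1-yl]propanoate | COC(=O)[C@@H](C)[C@H]1C=C(/C(C)=C\c2cc(CCC=C(C)C)oc2)C(=O)CC1 | intermediate
15 | carboxylic acid of 14 | OC(=O)[C@@H](C)[C@H]1C=C(/C(C)=C\c2cc(CCC=C(C)C)oc2)C(=O)CC1 | intermediate
16 | cis-fused keto lactone, 3-methyl-7-alkenylhexahydro-1-benzofuran-2,6-dione (methyl on the convex face, alkenyl equatorial) | [C@H]1(/C(C)=C\c2cc(CCC=C(C)C)oc2)C(=O)CC[C@H]2[C@H](C)C(=O)O[C@@H]12 | intermediate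
17 | cis-fused lactone tert-butyldimethylsilyl dienol ether | C1(/C(C)=C\c2cc(CCC=C(C)C)oc2)=C(O[Si](C)(C)C(C)(C)C)CC[C@H]2[C@H](C)C(=O)O[C@@H]12 | intermediate
18 | siloxycyclopropane (CH2 anti to the lactone ring) | [C@@]14(/C(C)=C\c2cc(CCC=C(C)C)oc2)C[C@]1(O[Si](C)(C)C(C)(C)C)CC[C@H]2[C@H](C)C(=O)O[C@H]24 | intermediate
19 | furan endoperoxide of 18 (the two new bridgehead carbons are not defined) | [C@@]14(/C(C)=C\C2=CC3(CCC=C(C)C)OOC2O3)C[C@]1(O[Si](C)(C)C(C)(C)C)CC[C@H]2[C@H](C)C(=O)O[C@H]24 | intermediate
20 | (Z)-4-oxo-2-enal silyl ether | [C@@]14(/C(C)=C\C(C=O)=C\C(=O)CCC=C(C)C)C[C@]1(O[Si](C)(C)C(C)(C)C)CC[C@H]2[C@H](C)C(=O)O[C@H]24 | intermediate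
21 | free cyclopropanol (Z)-4-oxo-2-enal | [C@@]14(/C(C)=C\C(C=O)=C\C(=O)CCC=C(C)C)C[C@]1(O)CC[C@H]2[C@H](C)C(=O)O[C@H]24 | intermediate
22 | spiro keto aldehyde (ring A closed, ring-B ketone free) | O=C(CCC=C(C)C)[C@H]1C[C@]2(C(C)=C[C@H]1C=O)C(=O)CC[C@H]1[C@H](C)C(=O)O[C@H]12 | intermediate
23 | bicyclo[2.2.2]octenone α-ketol | O=C(CCC=C(C)C)[C@H]1C[C@]23C(C)=C[C@H]1C(=O)[C@]2(O)CC[C@H]1[C@H](C)C(=O)O[C@H]13 | intermediate
24 | α-acetoxy ketone | O=C(CCC=C(C)C)[C@H]1C[C@]23C(C)=C[C@H]1C(=O)[C@]2(OC(C)=O)CC[C@H]1[C@H](C)C(=O)O[C@H]13 | intermediate
25 | methylenated α-acetoxy ketone | C=C(CCC=C(C)C)[C@H]1C[C@]23C(C)=C[C@H]1C(=O)[C@]2(OC(C)=O)CC[C@H]1[C@H](C)C(=O)O[C@H]13 | intermediate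
26 | monovalent copper enolate | C=C(CCC=C(C)C)[C@H]1C[C@]23C(C)=C[C@H]1C(O[Cu])=C2CC[C@H]1[C@H](C)C(=O)O[C@H]13 | intermediate
27 | CNP0385704.2 | C=C(CCC=C(C)C)[C@H]1C[C@]23C(C)=C[C@H]1C(=O)[C@]2(C)CC[C@H]1[C@H](C)C(=O)O[C@H]13 | target

**Totals.** The route has 15 steps in all. The longest linear sequence is 13 steps (steps 1–3 and 6–15).

**Steps most likely to fail**

1. **Step 12.** What may go wrong:
   - The cyclopropanol may open at the bond to the dienyl-substituted quaternary carbon. That would be a vinylogous retro-aldol ring expansion, and it is the most serious risk in the route.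
   - The zinc enolate may be captured by the new ketone in an aldol reaction.
   - The carbene may drive redox chemistry of the enal before the first bond forms.

   Fallback with known chemistry, starting from 20. Electrophilic mercuration of the siloxycyclopropane with Hg(OAc)2 attacks the least hindered CH2 and should give the β-(acetoxymercurio)methyl ketone F1. Iododemercuration with I2 gives the β-iodomethyl ketone F2. A tris(trimethylsilyl)silane/Et3B Giese cyclisation of F2 onto the doubly activated alkene then gives 22, now isolated. A separate triazolium/amine crossed benzoin closure converts 22 into 23, where the route is rejoined.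

2. **Step 9.** What may go wrong:
   - The carbenoid may attack the prenyl alkene, the furan or the alkenyl bridge instead of the silyl enol ether.
   - Zinc iodide may ionise the allylic lactone C–O bond.

   Fallback, starting from 4, which builds the cyclopropane before any competing alkene is present. Saponification gives the iodoenone acid F3. The conditions of step 8 give the iodo silyl enol ether lactone F4. Simmons–Smith cyclopropanation gives the iodocyclopropane F5. A Negishi coupling of F5 with the alkenylzinc bromide 13 (made from 11) rejoins the route at 18.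

3. **Step 15.** What may go wrong:
   - Proton transfer to the enolate may occur before alkylation.
   - The methylation may show poor facial selectivity.

   Fallback, starting from 25. SmI2/MeOH deacetoxylation gives the α-unsubstituted ketone F6. TMSOTf/Et3N gives the only possible trimethylsilyl enol ether F7. Simmons–Smith cyclopropanation from the open face next to the C(Me)=CH bridge gives the siloxycyclopropane F8. Acid-induced opening of the oxygenated carbon–CH2 bond (HCl, MeOH) turns the CH2 into the angular methyl and arrives at 27.

**Further compounds**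
F1 | step 12 | β-(acetoxymercurio)methyl ketone | CC(=O)O[Hg]C[C@]1(/C(C)=C\C(C=O)=C\C(=O)CCC=C(C)C)C(=O)CC[C@H]2[C@H](C)C(=O)O[C@H]21
F2 | step 12 | β-iodomethyl ketone | IC[C@]1(/C(C)=C\C(C=O)=C\C(=O)CCC=C(C)C)C(=O)CC[C@H]2[C@H](C)C(=O)O[C@H]21
F3 | step 9 | (2S)-2-[(1S)-3-iodo-4-oxocyclohex-2-en-1-yl]propanoic acid | OC(=O)[C@@H](C)[C@H]1C=C(I)C(=O)CC1
F4 | step 9 | cis-fused 7-iodo-6-(tert-butyldimethylsilyloxy) lactone enol ether | IC1=C(O[Si](C)(C)C(C)(C)C)CC[C@H]2[C@H](C)C(=O)O[C@@H]12
F5 | step 9 | iodo siloxycyclopropane (CH2 anti to the lactone ring) | I[C@@]14C[C@]1(O[Si](C)(C)C(C)(C)C)CC[C@H]2[C@H](C)C(=O)O[C@H]24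
F6 | step 15 | α-unsubstituted bicyclo[2.2.2]octenone | C=C(CCC=C(C)C)[C@H]1C[C@]23C(C)=C[C@H]1C(=O)[C@@H]2CC[C@H]1[C@H](C)C(=O)O[C@H]13
F7 | step 15 | trimethylsilyl enol ether of F6 | C=C(CCC=C(C)C)[C@H]1C[C@]23C(C)=C[C@H]1C(O[Si](C)(C)C)=C2CC[C@H]1[C@H](C)C(=O)O[C@H]13
F8 | step 15 | siloxycyclopropane of F7 (CH2 on the side of the C(Me)=CH bridge) | C=C(CCC=C(C)C)[C@H]1C[C@]23C(C)=C[C@H]1[C@@]4(O[Si](C)(C)C)C[C@@]24CC[C@H]1[C@H](C)C(=O)O[C@H]13
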